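Ring B (C5–C10) is disconnected across C9–C10 and C7–C8 into two aldehydes: β-homocyclocitral, which supplies ring A and C6–C7, and an E-enal that supplies C8, C9, C17 and the complete acylated side chain. An amine-catalysed formal [4+2] of the derived dienamine (C10=C5–C6=C7) with the enal should form both bonds, set C9 and C10 under catalyst control and, after loss of the amine, deliver the 7,8-olefin with C17 as the aldehyde. The feature exploited is cyclohexene ring B, whose quaternary C10 and C7=C8–C17 unit map onto a 1-amino-diene plus an enal. Luche reduction and hydrogenation of the 5,6-bond anti to the 10-methyl finish the ent-labdane.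

Key step: step 3

Remarks:
- Atom numbers are labdane numbers (ring A: C1–C5, C10; ring B: C5–C10; side chain C11–C16; C17 on C8). The target belongs to the ent series, (5R,9S,10R).
- Assumption: 30-hydroxytriacontanoic acid (1) is bought from a lipid supplier; geranyl chloride, crotonaldehyde and β-homocyclocitral are catalogue chemicals.
- The aminocatalyst of step 3 is (S)-2-[diphenyl(trimethylsilyloxy)methyl]pyrrolidine, C[Si](C)(C)OC(c1ccccc1)(c1ccccc1)[C@@H]1CCCN1.

Step 1
Reactants: 1 30-hydroxytriacontanoic acid; 2 geranyl chloride [(2E)-1-chloro-3,7-dimethylocta-2,6-diene]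
Product: 4 geranyl 30-hydroxytriacontanoate, via cesium 30-hydroxytriacontanoate 3 (not isolated)
Conditions: Cs2CO3 (1.0 equiv), n-Bu4NI (10 mol%), DMF/THF (1:1), 50 °C
Reagents that add atoms: none
Why: SN2 O-alkylation of the carboxylate by the primary allylic chloride; the un-ionised ω-hydroxyl does not compete, so no protecting group is needed, and the E-olefin of 2 becomes the 13E-olefin of the target.

Step 2
Reactants: 4 geranyl 30-hydroxytriacontanoate; 5 (E)-but-2-enal (crotonaldehyde)
Product: 6 (2E,6E)-3-methyl-8-oxoocta-2,6-dien-1-yl 30-hydroxytriacontanoate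
Conditions: 5 (8 equiv), second-generation Hoveyda–Grubbs catalyst RuCl2(H2IMes)(=CH–C6H4-2-OiPr) (5 mol%), CH2Cl2, 40 °C
Reagents that add atoms: none
Why: Olefin cross-metathesis: the electron-rich isopropylidene terminus should exchange with the electron-poor enal partner to give the E-enal and volatile 2-methylbut-2-ene, while the 2,3-olefin, hindered and deactivated by the allylic ester, should stay untouched.

Step 3
Reactants: 6 (2E,6E)-3-methyl-8-oxoocta-2,6-dien-1-yl 30-hydroxytriacontanoate; 7 β-homocyclocitral [2-(2,6,6-trimethylcyclohex-1-en-1-yl)acetaldehyde]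
Product: 10 15-(30-hydroxytriacontanoyloxy)-ent-labda-5,7,13E-trien-17-al, (9S,10S), via catalyst-bound dienamine 8 (not isolated), via 7-amino aldehyde cycloadduct 9 (not isolated)
Conditions: 7 (2 equiv), (S)-2-[diphenyl(trimethylsilyloxy)methyl]pyrrolidine (20 mol%), PhCO2H (20 mol%), CHCl3, 25 to 40 °C, 6 added slowly
Reagents that add atoms: none
Why: Proposed new method: the amine condenses with the β,γ-unsaturated aldehyde 7 to the 1-amino-diene 8 (N–C7=C6–C5=C10, HOMO raised, largest coefficient at C10), which adds across C10 and C7 to the C9=C8 bond of enal 6 (free or as its iminium ion) in a concerted endo [4+2] or a stepwise vinylogous Michael (C10–C9) then Mannich (C8–C7) sequence, after which E1cB loss of the amine from 9 frees the catalyst and leaves the C7=C8 bond conjugated to the C17 aldehyde. The closest known reaction type is the secondary-amine-catalysed dienamine/iminium formal [4+2] of two enals with catalyst release by elimination, which has not been shown for a dienamine whose reacting terminus is a fully substituted ring carbon flanked by a gem-dimethyl group. Ring B closes by intermolecular [4+2] cycloaddition (in the stepwise limit by a 6-(enolexo)-exo-trig Mannich closure). C10 is set by the catalyst, whose diphenyl(silyloxy)methyl group shields one face of the s-trans (E)-dienamine so that the enal bonds to the open face, which for the (S)-amine is expected to give the 10-methyl configuration of the target. C9 is set relative to C10 by the E geometry of 6 and the endo position of its formyl group, which places C11 cis to the 10-methyl. The step needs bond formation at hindered C10 instead of C6 and cross-reaction instead of enal self-condensation; the amino donor on C7 fixes the regiochemistry, only the C10 adduct can cyclise and turn the catalyst over, and excess 7 with slow addition of 6 holds the enal concentration low.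

Step 4
Reactants: 10 15-(30-hydroxytriacontanoyloxy)-ent-labda-5,7,13E-trien-17-al
Product: 11 ent-labda-5,7,13E-triene-15,17-diol 15-(30-hydroxytriacontanoate), (9S,10S)
Conditions: NaBH4, CeCl3·7H2O, MeOH/THF, 0 °C
Reagents that add atoms: none
Why: Luche reduction: cerium-assisted 1,2-hydride addition to the conjugated aldehyde should give the dienyl carbinol without touching the ester, the ring diene or C9.

Step 5
Reactants: 11 ent-labda-5,7,13E-triene-15,17-diol 15-(30-hydroxytriacontanoate)
Product: 12 ent-labda-7,13E-diene-15,17-diol 15-(30-hydroxytriacontanoate), (5R,9S,10R), the target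
Conditions: H2 (1 atm), Raney Ni (W-2), EtOAc, 20 °C, stopped after 1 equiv of H2
Reagents that add atoms: none
Why: Heterogeneous partial hydrogenation of a homoannular 5,7-diene: as with steroidal 5,7-dienes over Raney Ni, the conjugated diene should be taken up before isolated trisubstituted olefins, and H2 should add across C5–C6 from the face opposite the axial 10-methyl and the C9 side chain, which sets the trans ring fusion at C5 and leaves the 7,8- and 13,14-olefins.

Compound list
1 | 30-hydroxytriacontanoic acid | OC(=O)CCCCCCCCCCCCCCCCCCCCCCCCCCCCCO | starting material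
2 | geranyl chloride, (2E)-1-chloro-3,7-dimethylocta-2,6-diene | CC(C)=CCC/C(C)=C/CCl | starting material
3 | cesium 30-hydroxytriacontanoate | [Cs+].[O-]C(=O)CCCCCCCCCCCCCCCCCCCCCCCCCCCCCO | intermediate
4 | geranyl 30-hydroxytriacontanoate, (2E)-3,7-dimethylocta-2,6-dien-1-yl ester | C/C(=C\COC(=O)CCCCCCCCCCCCCCCCCCCCCCCCCCCCCO)CCC=C(C)C | intermediate
5 | (E)-but-2-enal (crotonaldehyde) | C/C=C/C=O | starting material
6 | (2E,6E)-3-methyl-8-oxoocta-2,6-dien-1-yl 30-hydroxytriacontanoate | C/C(=C\COC(=O)CCCCCCCCCCCCCCCCCCCCCCCCCCCCCO)CC/C=C/C=O | intermediate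
7 | β-homocyclocitral, 2-(2,6,6-trimethylcyclohex-1-en-1-yl)acetaldehyde | CC1=C(CC=O)C(C)(C)CCC1 | starting material
8 | (S)-2-[diphenyl(trimethylsilyloxy)methyl]-1-[(E)-2-(2,6,6-trimethylcyclohex-1-en-1-yl)ethenyl]pyrrolidine (dienamine) | CC1=C(/C=C/N2CCC[C@H]2C(O[Si](C)(C)C)(c2ccccc2)c2ccccc2)C(C)(C)CCC1 | intermediate
9 | 15-(30-hydroxytriacontanoyloxy)-7-{(S)-2-[diphenyl(trimethylsilyloxy)methyl]pyrrolidin-1-yl}-ent-labda-5,13E-dien-17-al; 7-N, 8-CHO and 9-H cis, all trans to CH3-10 | C/C(=C\COC(=O)CCCCCCCCCCCCCCCCCCCCCCCCCCCCCO)CC[C@@H]1[C@@H](C=O)[C@@H](N2CCC[C@H]2C(O[Si](C)(C)C)(c2ccccc2)c2ccccc2)C=C2C(C)(C)CCC[C@@]12C | intermediate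
10 | 15-(30-hydroxytriacontanoyloxy)-ent-labda-5,7,13E-trien-17-al; (2E)-5-[(1S,8aS)-2-formyl-5,5,8a-trimethyl-1,5,6,7,8,8a-hexahydronaphthalen-1-yl]-3-methylpent-2-en-1-yl 30-hydroxytriacontanoate | C/C(=C\COC(=O)CCCCCCCCCCCCCCCCCCCCCCCCCCCCCO)CC[C@@H]1C(C=O)=CC=C2C(C)(C)CCC[C@@]12C | intermediate
11 | ent-labda-5,7,13E-triene-15,17-diol 15-(30-hydroxytriacontanoate); (2E)-5-[(1S,8aS)-2-(hydroxymethyl)-5,5,8a-trimethyl-1,5,6,7,8,8a-hexahydronaphthalen-1-yl]-3-methylpent-2-en-1-yl 30-hydroxytriacontanoate | C/C(=C\COC(=O)CCCCCCCCCCCCCCCCCCCCCCCCCCCCCO)CC[C@@H]1C(CO)=CC=C2C(C)(C)CCC[C@@]12C | intermediate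
12 | ent-labda-7,13E-diene-15,17-diol 15-(30-hydroxytriacontanoate); (2E)-5-[(1S,4aR,8aR)-2-(hydroxymethyl)-5,5,8a-trimethyl-1,4,4a,5,6,7,8,8a-octahydronaphthalen-1-yl]-3-methylpent-2-en-1-yl 30-hydroxytriacontanoate | C/C(=C\COC(=O)CCCCCCCCCCCCCCCCCCCCCCCCCCCCCO)CC[C@@H]1C(CO)=CC[C@@H]2C(C)(C)CCC[C@@]12C | target

Total step count: 5. Longest linear sequence: 5 steps (1 → 4 → 6 → 10 → 11 → 12).

Steps most likely to fail

1. Step 3 (Proposed new method). The dienamine may react through its unhindered α-carbon C6 or not at all at the fully substituted C10. The enal 6 may also self-condense through its own dienamine, and facial control by the catalyst may erode at the higher temperature a slow reaction would need. The fallback uses known chemistry, an iminium-catalysed Diels–Alder reaction of an isolated 1-acyloxy diene, and sets out from 7. Aldehyde 7 is converted with Ac2O, Et3N and DMAP into the dienyl acetate (E)-2-(2,6,6-trimethylcyclohex-1-en-1-yl)ethenyl acetate F1. F1 then serves as the diene towards enal 6, which is activated as its iminium ion by 5-benzyl-2-tert-butyl-3-methylimidazolidin-4-one trifluoroacetate (the enantiomer whose benzyl group leaves the Re face of C9 open) in aqueous MeCN. The acetoxy donor on C7 directs C10 to C9 as before, and the endo cycloadduct should be 7-acetoxy-15-(30-hydroxytriacontanoyloxy)-ent-labda-5,13E-dien-17-al F2. Treatment of F2 with DBU eliminates acetic acid (E1cB) and the route is rejoined at 10.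

2. Step 5. Site selectivity within the ring diene may be lost, by saturation of the less hindered 7,8-bond or by 1,4-addition. The allylic ester olefin of the side chain may also be hydrogenated or hydrogenolysed. The fallback sets out from 10, before step 4, and uses a homogeneous catalyst that takes only cisoid conjugated dienes. Hydrogenation of 10 with (η6-naphthalene)Cr(CO)3 and H2 in THF at 45 °C should add hydrogen 1,4 across C5 and C8 from the face opposite the 10-methyl and leave isolated olefins alone. This should give the β,γ-unsaturated aldehyde 15-(30-hydroxytriacontanoyloxy)-ent-labda-6,13E-dien-17-al (5-H, 8-H and 9-H cis) F3. DBU in CH2Cl2 then moves the olefin into conjugation with the formyl group to give 15-(30-hydroxytriacontanoyloxy)-ent-labda-7,13E-dien-17-al F4. Luche reduction of F4 (NaBH4, CeCl3·7H2O, MeOH, 0 °C) rejoins the route at 12.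

3. Step 2. Metathesis of the trisubstituted olefin may stall, and the enal may decompose the catalyst before conversion is complete. The fallback sets out from 4 and replaces metathesis by oxidative cleavage and olefination. mCPBA (CH2Cl2, 0 °C) should epoxidise the electron-rich terminal olefin selectively to 6,7-epoxygeranyl 30-hydroxytriacontanoate (racemic at the epoxide) F5. H5IO6 in THF/Et2O cleaves F5 to (2E)-3-methyl-6-oxohex-2-en-1-yl 30-hydroxytriacontanoate F6. A Wittig reaction of F6 with Ph3P=CHCHO (toluene, 80 °C) gives the E-enal and rejoins the route at 6.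

Further compounds
F1 | step 3 | (E)-2-(2,6,6-trimethylcyclohex-1-en-1-yl)ethenyl acetate | CC1=C(/C=C/OC(C)=O)C(C)(C)CCC1
F2 | step 3 | 7-acetoxy-15-(30-hydroxytriacontanoyloxy)-ent-labda-5,13E-dien-17-al (7-OAc, 8-CHO and 9-H cis, trans to CH3-10) | C/C(=C\COC(=O)CCCCCCCCCCCCCCCCCCCCCCCCCCCCCO)CC[C@@H]1[C@@H](C=O)[C@@H](OC(C)=O)C=C2C(C)(C)CCC[C@@]12C
F3 | step 5 | 15-(30-hydroxytriacontanoyloxy)-ent-labda-6,13E-dien-17-al (5-H, 8-H and 9-H cis) | C/C(=C\COC(=O)CCCCCCCCCCCCCCCCCCCCCCCCCCCCCO)CC[C@@H]1[C@H](C=O)C=C[C@@H]2C(C)(C)CCC[C@@]12C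
F4 | step 5 | 15-(30-hydroxytriacontanoyloxy)-ent-labda-7,13E-dien-17-al | C/C(=C\COC(=O)CCCCCCCCCCCCCCCCCCCCCCCCCCCCCO)CC[C@@H]1C(C=O)=CC[C@@H]2C(C)(C)CCC[C@@]12C
F5 | step 2 | 6,7-epoxygeranyl 30-hydroxytriacontanoate (racemic epoxide) | C/C(=C\COC(=O)CCCCCCCCCCCCCCCCCCCCCCCCCCCCCO)CCC1OC1(C)C
F6 | step 2 | (2E)-3-methyl-6-oxohex-2-en-1-yl 30-hydroxytriacontanoate | C/C(=C\COC(=O)CCCCCCCCCCCCCCCCCCCCCCCCCCCCCO)CCC=O
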